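## Retrosynthetic overview

1. Target 38 comes from its octadeca-O-benzyl ether 37 by one hydrogenolysis. Rings are lettered A to G from the 2,4,6-trihydroxyphenoxy end to the 3,4,5-trihydroxyphenoxy end.
2. 37 is cut at the B–C ether: pentamer phenol 36 (rings C–G) plus aryl iodide 24 (rings A–B), joined by Ullmann coupling.
3. In 24, ring A is built de novo on the ring-B oxygen: intermolecular Claisen condensation of aryloxymalonate 18 with dimethyl 3-oxoglutarate 19, Dieckmann closure and aromatisation, O-benzylation, then loss of both ester groups.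
4. 36 comes from four Ullmann coupling / Baeyer–Villiger cycles that make the G–F, F–E, E–D and D–C ethers in that order. Each new ring arrives as a halobenzaldehyde (10, 7, 16, 7) whose CHO becomes the next phenol.
5. Ring formation: only ring A is constructed (inside 24, before the last coupling). Rings B–G are bought as arenes (5-iodovanillin, methyl gallate, 4-bromo-3,5-dihydroxybenzoic acid).

Assumption: the target has no stereocentre or hindered axis (achiral), so no stereocontrol is needed; all 18 OH groups are carried as benzyl ethers (Bn).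

## Route

Step 1
Reactants: 1 methyl gallate (methyl 3,4,5-trihydroxybenzoate)
Product: 2 methyl 3,4,5-tris(benzyloxy)benzoate
Conditions: BnBr (3.5 equiv), K2CO3, DMF, 60 °C
Reagents that add atoms: benzyl bromide, BrCc1ccccc1
Why: Williamson ether synthesis on three acidic phenols with no competing site.

Step 2
Reactants: 2 methyl 3,4,5-tris(benzyloxy)benzoate
Product: 3 [3,4,5-tris(benzyloxy)phenyl]methanol
Conditions: LiAlH4, THF, 0 °C to rt; NaOH/H2O work-up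
Reagents that add atoms: none
Why: Hydride reduction of the ester to the benzylic alcohol; benzyl ethers are inert.

Step 3
Reactants: 3 [3,4,5-tris(benzyloxy)phenyl]methanol
Product: 4 3,4,5-tris(benzyloxy)benzaldehyde
Conditions: activated MnO2 (10 equiv), CH2Cl2, rt
Reagents that add atoms: none
Why: Selective MnO2 oxidation of a benzylic alcohol, which stops at the aldehyde.

Step 4
Reactants: 4 3,4,5-tris(benzyloxy)benzaldehyde
Product: 6 3,4,5-tris(benzyloxy)phenol (ring G), via aryl formate 5 (not isolated)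
Conditions: mCPBA (1.5 equiv), CH2Cl2, 0 °C to rt; aq. NaHCO3/Na2S2O3 wash; then K2CO3 (cat.), MeOH, rt
Reagents that add atoms: mCPBA, OOC(=O)c1cccc(Cl)c1
Why: Baeyer–Villiger (Dakin-type) oxidation, where the electron-rich aryl group migrates to give the formate, which is methanolysed to the phenol.

Step 5
Reactants: 4 3,4,5-tris(benzyloxy)benzaldehyde
Product: 7 2-bromo-3,4,5-tris(benzyloxy)benzaldehyde (block for rings C and E)
Conditions: NBS (1.05 equiv), MeCN, rt, dark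
Reagents that add atoms: N-bromosuccinimide, BrN1C(=O)CCC1=O
Why: Electrophilic aromatic bromination at the equivalent 2/6 positions, activated by ortho and para benzyloxy groups; the pendant benzyl rings are far less reactive.

Step 6
Reactants: 8 5-iodovanillin (4-hydroxy-3-iodo-5-methoxybenzaldehyde)
Product: 9 3,4-dihydroxy-5-iodobenzaldehyde
Conditions: AlCl3 (1.2 equiv), pyridine (4.5 equiv), CH2Cl2, reflux; aq. HCl
Reagents that add atoms: none
Why: Chelation-assisted Lewis-acid O-demethylation of the guaiacol unit, with pyridine accepting the methyl group.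

Step 7
Reactants: 9 3,4-dihydroxy-5-iodobenzaldehyde
Product: 10 3,4-bis(benzyloxy)-5-iodobenzaldehyde (block for ring F; precursor of ring B)
Conditions: BnBr (2.4 equiv), K2CO3, DMF, 50 °C
Reagents that add atoms: benzyl bromide, BrCc1ccccc1
Why: Williamson ether synthesis of both catechol hydroxyls.

Step 8
Reactants: 10 3,4-bis(benzyloxy)-5-iodobenzaldehyde
Product: 12 3,4-bis(benzyloxy)-5-iodophenol, via iodoaryl formate 11 (not isolated)
Conditions: mCPBA (1.5 equiv), CH2Cl2, 0 °C to rt; aq. NaHCO3/Na2S2O3 wash; then K2CO3 (cat.), MeOH, rt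
Reagents that add atoms: mCPBA, OOC(=O)c1cccc(Cl)c1
Why: Baeyer–Villiger oxidation assisted by the para benzyloxy group; the aryl iodide is not oxidised without a strong acid activator.

Step 9
Reactants: 13 4-bromo-3,5-dihydroxybenzoic acid
Product: 14 benzyl 3,5-bis(benzyloxy)-4-bromobenzoate
Conditions: BnBr (3.5 equiv), K2CO3, DMF, 60 °C
Reagents that add atoms: benzyl bromide, BrCc1ccccc1
Why: Williamson O-alkylation of both phenols and the carboxylate in one operation.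

Step 10
Reactants: 14 benzyl 3,5-bis(benzyloxy)-4-bromobenzoate
Product: 15 [3,5-bis(benzyloxy)-4-bromophenyl]methanol
Conditions: DIBAL-H (2.5 equiv), CH2Cl2, −78 to 0 °C; Rochelle-salt work-up
Reagents that add atoms: none
Why: Ester reduction with DIBAL-H, which leaves the aryl bromide and benzyl ethers intact.

Step 11
Reactants: 15 [3,5-bis(benzyloxy)-4-bromophenyl]methanol
Product: 16 3,5-bis(benzyloxy)-4-bromobenzaldehyde (block for ring D)
Conditions: activated MnO2 (10 equiv), CH2Cl2, rt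
Reagents that add atoms: none
Why: Selective benzylic alcohol oxidation with MnO2.

Step 12
Reactants: 12 3,4-bis(benzyloxy)-5-iodophenol; 17 dimethyl chloromalonate (dimethyl 2-chloropropanedioate)
Product: 18 dimethyl 2-[3,4-bis(benzyloxy)-5-iodophenoxy]propanedioate
Conditions: K2CO3, acetone, reflux
Reagents that add atoms: none
Why: SN2 O-alkylation of an unhindered phenoxide by the activated α-chloromalonate (Williamson), a standard route to aryloxymalonates.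

Step 13
Reactants: 18 dimethyl 2-[3,4-bis(benzyloxy)-5-iodophenoxy]propanedioate; 19 dimethyl 3-oxopentanedioate (dimethyl 1,3-acetonedicarboxylate)
Product: 21 dimethyl 5-[3,4-bis(benzyloxy)-5-iodophenoxy]-2,4,6-trihydroxybenzene-1,3-dicarboxylate, via acyclic Claisen adduct 20 (not isolated)
Conditions: NaH (2.5 equiv, two portions), THF, 0 °C to rt; then xylene, 140 °C with MeOH distilled off, dark; aq. HCl
Reagents that add atoms: none
Why: Intermolecular Claisen condensation in which the preformed sodium enolate of 19 C-acylates one ester of 18 to give 20, followed by Dieckmann closure onto the second malonate ester and enolisation to the aromatic phloroglucinol diester (trapped as its phenoxide), which makes the sequence irreversible; no stereocentre is formed.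

Step 14
Reactants: 21 dimethyl 5-[3,4-bis(benzyloxy)-5-iodophenoxy]-2,4,6-trihydroxybenzene-1,3-dicarboxylate
Product: 22 dimethyl 2,4,6-tris(benzyloxy)-5-[3,4-bis(benzyloxy)-5-iodophenoxy]benzene-1,3-dicarboxylate
Conditions: BnBr (4 equiv), K2CO3, DMF, 80 °C
Reagents that add atoms: benzyl bromide, BrCc1ccccc1
Why: Williamson O-benzylation; every ring carbon is substituted, so the C-benzylation typical of phloroglucinols cannot occur.

Step 15
Reactants: 22 dimethyl 2,4,6-tris(benzyloxy)-5-[3,4-bis(benzyloxy)-5-iodophenoxy]benzene-1,3-dicarboxylate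
Product: 24 1,3,5-tris(benzyloxy)-2-[3,4-bis(benzyloxy)-5-iodophenoxy]benzene (rings A–B), via diacid 23 (not isolated)
Conditions: KOH, DMSO/H2O, 90 °C; then AcOH to pH 4, 1,4-dioxane, 100 °C
Reagents that add atoms: none
Why: Saponification of the hindered esters followed by acid-promoted protodecarboxylation, which is easy because each carboxyl carbon is ortho, ortho and para to alkoxy groups (ipso-protonation).

Step 16
Reactants: 6 3,4,5-tris(benzyloxy)phenol; 10 3,4-bis(benzyloxy)-5-iodobenzaldehyde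
Product: 25 3,4-bis(benzyloxy)-5-[3,4,5-tris(benzyloxy)phenoxy]benzaldehyde (rings F–G)
Conditions: CuI (10 mol%), picolinic acid (20 mol%), K3PO4 (2 equiv), DMSO, 90 °C, Ar
Reagents that add atoms: none
Why: Cu-catalysed Ullmann diaryl ether synthesis between an unhindered phenol and an aryl iodide with one ortho substituent; the non-enolisable aldehyde is tolerated.

Step 17
Reactants: 25 dimer aldehyde
Product: 27 3,4-bis(benzyloxy)-5-[3,4,5-tris(benzyloxy)phenoxy]phenol, via dimer formate 26 (not isolated)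
Conditions: mCPBA (1.5 equiv), CH2Cl2, 0 °C to rt; aq. NaHCO3/Na2S2O3 wash; then K2CO3 (cat.), MeOH, rt
Reagents that add atoms: mCPBA, OOC(=O)c1cccc(Cl)c1
Why: Baeyer–Villiger oxidation of an electron-rich benzaldehyde (para benzyloxy), then formate methanolysis; diaryl and benzyl ethers are stable.

Step 18
Reactants: 27 dimer phenol; 7 2-bromo-3,4,5-tris(benzyloxy)benzaldehyde
Product: 28 3,4,5-tris(benzyloxy)-2-{3,4-bis(benzyloxy)-5-[3,4,5-tris(benzyloxy)phenoxy]phenoxy}benzaldehyde (rings E–G)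
Conditions: CuI (20 mol%), picolinic acid (40 mol%), K3PO4 (2 equiv), DMSO, 100 °C, Ar
Reagents that add atoms: none
Why: Ullmann ether coupling of an unhindered phenol with a bromide activated by the ortho formyl group, as in classical couplings of 2-bromo-3,4,5-trialkoxybenzoyl derivatives.

Step 19
Reactants: 28 trimer aldehyde
Product: 30 3,4,5-tris(benzyloxy)-2-{3,4-bis(benzyloxy)-5-[3,4,5-tris(benzyloxy)phenoxy]phenoxy}phenol, via trimer formate 29 (not isolated)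
Conditions: mCPBA (1.5 equiv), CH2Cl2, 0 °C to rt; aq. NaHCO3/Na2S2O3 wash; then K2CO3 (cat.), MeOH, rt
Reagents that add atoms: mCPBA, OOC(=O)c1cccc(Cl)c1
Why: Baeyer–Villiger oxidation of a benzaldehyde with ortho aryloxy and para benzyloxy donors, then methanolysis.

Step 20
Reactants: 30 trimer phenol; 16 3,5-bis(benzyloxy)-4-bromobenzaldehyde
Product: 31 3,5-bis(benzyloxy)-4-(aryloxy)benzaldehyde, in which aryloxy is the oxy residue of phenol 30 (rings D–G)
Conditions: CuI (30 mol%), picolinic acid (60 mol%), K3PO4 (2.5 equiv), DMSO, 110 °C, Ar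
Reagents that add atoms: none
Why: Ullmann coupling to the tri-ortho-substituted D–E ether, helped by the para formyl group of 16 and a ligand system made for hindered diaryl ethers.

Step 21
Reactants: 31 tetramer aldehyde
Product: 33 3,5-bis(benzyloxy)-4-(aryloxy)phenol, aryloxy as in 31, via tetramer formate 32 (not isolated)
Conditions: mCPBA (1.5 equiv), CH2Cl2, 0 °C to rt; aq. NaHCO3/Na2S2O3 wash; then K2CO3 (cat.), MeOH, rt
Reagents that add atoms: mCPBA, OOC(=O)c1cccc(Cl)c1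
Why: Baeyer–Villiger oxidation of a 3,4,5-trioxygenated benzaldehyde (as in the standard route to 3,4,5-trialkoxyphenols), then methanolysis.

Step 22
Reactants: 33 tetramer phenol; 7 2-bromo-3,4,5-tris(benzyloxy)benzaldehyde
Product: 34 3,4,5-tris(benzyloxy)-2-(aryloxy)benzaldehyde, in which aryloxy is the oxy residue of phenol 33 (rings C–G)
Conditions: CuI (20 mol%), picolinic acid (40 mol%), K3PO4 (2 equiv), DMSO, 100 °C, Ar
Reagents that add atoms: none
Why: Same Ullmann ether coupling as step 18: unhindered phenol plus ortho-formyl-activated bromide.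

Step 23
Reactants: 34 pentamer aldehyde
Product: 36 3,4,5-tris(benzyloxy)-2-(aryloxy)phenol, aryloxy as in 34, via pentamer formate 35 (not isolated)
Conditions: mCPBA (1.5 equiv), CH2Cl2, 0 °C to rt; aq. NaHCO3/Na2S2O3 wash; then K2CO3 (cat.), MeOH, rt
Reagents that add atoms: mCPBA, OOC(=O)c1cccc(Cl)c1
Why: Baeyer–Villiger oxidation and methanolysis as in step 19; ring A, the most oxidisable ring, is not yet in the molecule.

Step 24
Reactants: 36 pentamer phenol; 24 ring A–B aryl iodide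
Product: 37 octadeca-O-benzyl ether of the target (all 18 hydroxyls as OBn)
Conditions: CuI (30 mol%), picolinic acid (60 mol%), K3PO4 (3 equiv), DMSO/1,4-dioxane, 100 °C, Ar
Reagents that add atoms: none
Why: Convergent Ullmann diaryl ether coupling of a phenol and an aryl iodide that each carry one ortho oxygen substituent.

Step 25
Reactants: 37 octadeca-O-benzyl ether
Product: 38 target heptamer (CNP0137585.0)
Conditions: H2 (1 atm), 20% Pd(OH)2/C, THF/MeOH 1:1, rt; filter and concentrate under Ar; Sephadex LH-20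
Reagents that add atoms: none
Why: Global hydrogenolysis of benzyl aryl ethers under neutral, reducing conditions, which leaves the diaryl ethers intact and protects the air-sensitive polyphenol.

## Compound list

1 | methyl gallate | COC(=O)c1cc(O)c(O)c(O)c1 | starting material
2 | methyl 3,4,5-tris(benzyloxy)benzoate | COC(=O)c1cc(OCc2ccccc2)c(OCc2ccccc2)c(OCc2ccccc2)c1 | intermediate
3 | [3,4,5-tris(benzyloxy)phenyl]methanol | OCc1cc(OCc2ccccc2)c(OCc2ccccc2)c(OCc2ccccc2)c1 | intermediate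
4 | 3,4,5-tris(benzyloxy)benzaldehyde | O=Cc1cc(OCc2ccccc2)c(OCc2ccccc2)c(OCc2ccccc2)c1 | intermediate
5 | 3,4,5-tris(benzyloxy)phenyl formate | O=COc1cc(OCc2ccccc2)c(OCc2ccccc2)c(OCc2ccccc2)c1 | intermediate (not isolated)
6 | 3,4,5-tris(benzyloxy)phenol | Oc1cc(OCc2ccccc2)c(OCc2ccccc2)c(OCc2ccccc2)c1 | intermediate
7 | 2-bromo-3,4,5-tris(benzyloxy)benzaldehyde | O=Cc1cc(OCc2ccccc2)c(OCc2ccccc2)c(OCc2ccccc2)c1Br | intermediate
8 | 5-iodovanillin | COc1cc(C=O)cc(I)c1O | starting material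
9 | 3,4-dihydroxy-5-iodobenzaldehyde | O=Cc1cc(O)c(O)c(I)c1 | intermediate
10 | 3,4-bis(benzyloxy)-5-iodobenzaldehyde | O=Cc1cc(I)c(OCc2ccccc2)c(OCc2ccccc2)c1 | intermediate
11 | 3,4-bis(benzyloxy)-5-iodophenyl formate | O=COc1cc(I)c(OCc2ccccc2)c(OCc2ccccc2)c1 | intermediate (not isolated)
12 | 3,4-bis(benzyloxy)-5-iodophenol | Oc1cc(I)c(OCc2ccccc2)c(OCc2ccccc2)c1 | intermediate
13 | 4-bromo-3,5-dihydroxybenzoic acid | OC(=O)c1cc(O)c(Br)c(O)c1 | starting material
14 | benzyl 3,5-bis(benzyloxy)-4-bromobenzoate | O=C(OCc1ccccc1)c1cc(OCc2ccccc2)c(Br)c(OCc2ccccc2)c1 | intermediate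
15 | [3,5-bis(benzyloxy)-4-bromophenyl]methanol | OCc1cc(OCc2ccccc2)c(Br)c(OCc2ccccc2)c1 | intermediate
16 | 3,5-bis(benzyloxy)-4-bromobenzaldehyde | O=Cc1cc(OCc2ccccc2)c(Br)c(OCc2ccccc2)c1 | intermediate
17 | dimethyl chloromalonate | COC(=O)C(Cl)C(=O)OC | starting material
18 | dimethyl 2-[3,4-bis(benzyloxy)-5-iodophenoxy]propanedioate | COC(=O)C(Oc1cc(I)c(OCc2ccccc2)c(OCc2ccccc2)c1)C(=O)OC | intermediate
19 | dimethyl 3-oxopentanedioate | COC(=O)CC(=O)CC(=O)OC | starting material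
20 | trimethyl 1-[3,4-bis(benzyloxy)-5-iodophenoxy]-2,4-dioxopentane-1,3,5-tricarboxylate | COC(=O)C(Oc1cc(I)c(OCc2ccccc2)c(OCc2ccccc2)c1)C(=O)C(C(=O)OC)C(=O)CC(=O)OC | intermediate (not isolated)
21 | dimethyl 5-[3,4-bis(benzyloxy)-5-iodophenoxy]-2,4,6-trihydroxybenzene-1,3-dicarboxylate | COC(=O)c1c(O)c(C(=O)OC)c(O)c(Oc2cc(I)c(OCc3ccccc3)c(OCc3ccccc3)c2)c1O | intermediate
22 | dimethyl 2,4,6-tris(benzyloxy)-5-[3,4-bis(benzyloxy)-5-iodophenoxy]benzene-1,3-dicarboxylate | COC(=O)c1c(OCc2ccccc2)c(C(=O)OC)c(OCc2ccccc2)c(Oc2cc(I)c(OCc3ccccc3)c(OCc3ccccc3)c2)c1OCc1ccccc1 | intermediate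
23 | 2,4,6-tris(benzyloxy)-5-[3,4-bis(benzyloxy)-5-iodophenoxy]benzene-1,3-dicarboxylic acid | OC(=O)c1c(OCc2ccccc2)c(C(O)=O)c(OCc2ccccc2)c(Oc2cc(I)c(OCc3ccccc3)c(OCc3ccccc3)c2)c1OCc1ccccc1 | intermediate (not isolated)
24 | 1,3,5-tris(benzyloxy)-2-[3,4-bis(benzyloxy)-5-iodophenoxy]benzene | Ic1cc(Oc2c(OCc3ccccc3)cc(OCc3ccccc3)cc2OCc2ccccc2)cc(OCc2ccccc2)c1OCc1ccccc1 | intermediate
25 | 3,4-bis(benzyloxy)-5-[3,4,5-tris(benzyloxy)phenoxy]benzaldehyde | O=Cc1cc(Oc2cc(OCc3ccccc3)c(OCc3ccccc3)c(OCc3ccccc3)c2)c(OCc2ccccc2)c(OCc2ccccc2)c1 | intermediate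
26 | 3,4-bis(benzyloxy)-5-[3,4,5-tris(benzyloxy)phenoxy]phenyl formate | O=COc1cc(Oc2cc(OCc3ccccc3)c(OCc3ccccc3)c(OCc3ccccc3)c2)c(OCc2ccccc2)c(OCc2ccccc2)c1 | intermediate (not isolated)
27 | 3,4-bis(benzyloxy)-5-[3,4,5-tris(benzyloxy)phenoxy]phenol | Oc1cc(Oc2cc(OCc3ccccc3)c(OCc3ccccc3)c(OCc3ccccc3)c2)c(OCc2ccccc2)c(OCc2ccccc2)c1 | intermediate
28 | trimer aldehyde: 3,4,5-tris(benzyloxy)-2-(aryloxy)benzaldehyde, aryloxy = oxy residue of 27 | O=Cc1cc(OCc2ccccc2)c(OCc2ccccc2)c(OCc2ccccc2)c1Oc1cc(Oc2cc(OCc3ccccc3)c(OCc3ccccc3)c(OCc3ccccc3)c2)c(OCc2ccccc2)c(OCc2ccccc2)c1 | intermediate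
29 | trimer formate: formate ester of 30 | O=COc1cc(OCc2ccccc2)c(OCc2ccccc2)c(OCc2ccccc2)c1Oc1cc(Oc2cc(OCc3ccccc3)c(OCc3ccccc3)c(OCc3ccccc3)c2)c(OCc2ccccc2)c(OCc2ccccc2)c1 | intermediate (not isolated)
30 | trimer phenol: 3,4,5-tris(benzyloxy)-2-(aryloxy)phenol, aryloxy = oxy residue of 27 | Oc1cc(OCc2ccccc2)c(OCc2ccccc2)c(OCc2ccccc2)c1Oc1cc(Oc2cc(OCc3ccccc3)c(OCc3ccccc3)c(OCc3ccccc3)c2)c(OCc2ccccc2)c(OCc2ccccc2)c1 | intermediate
31 | tetramer aldehyde: 3,5-bis(benzyloxy)-4-(aryloxy)benzaldehyde, aryloxy = oxy residue of 30 | O=Cc1cc(OCc2ccccc2)c(Oc2cc(OCc3ccccc3)c(OCc3ccccc3)c(OCc3ccccc3)c2Oc2cc(Oc3cc(OCc4ccccc4)c(OCc4ccccc4)c(OCc4ccccc4)c3)c(OCc3ccccc3)c(OCc3ccccc3)c2)c(OCc2ccccc2)c1 | intermediate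
32 | tetramer formate: formate ester of 33 | O=COc1cc(OCc2ccccc2)c(Oc2cc(OCc3ccccc3)c(OCc3ccccc3)c(OCc3ccccc3)c2Oc2cc(Oc3cc(OCc4ccccc4)c(OCc4ccccc4)c(OCc4ccccc4)c3)c(OCc3ccccc3)c(OCc3ccccc3)c2)c(OCc2ccccc2)c1 | intermediate (not isolated)
33 | tetramer phenol: 3,5-bis(benzyloxy)-4-(aryloxy)phenol, aryloxy = oxy residue of 30 | Oc1cc(OCc2ccccc2)c(Oc2cc(OCc3ccccc3)c(OCc3ccccc3)c(OCc3ccccc3)c2Oc2cc(Oc3cc(OCc4ccccc4)c(OCc4ccccc4)c(OCc4ccccc4)c3)c(OCc3ccccc3)c(OCc3ccccc3)c2)c(OCc2ccccc2)c1 | intermediate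
34 | pentamer aldehyde: 3,4,5-tris(benzyloxy)-2-(aryloxy)benzaldehyde, aryloxy = oxy residue of 33 | O=Cc1cc(OCc2ccccc2)c(OCc2ccccc2)c(OCc2ccccc2)c1Oc1cc(OCc2ccccc2)c(Oc2cc(OCc3ccccc3)c(OCc3ccccc3)c(OCc3ccccc3)c2Oc2cc(Oc3cc(OCc4ccccc4)c(OCc4ccccc4)c(OCc4ccccc4)c3)c(OCc3ccccc3)c(OCc3ccccc3)c2)c(OCc2ccccc2)c1 | intermediate
35 | pentamer formate: formate ester of 36 | O=COc1cc(OCc2ccccc2)c(OCc2ccccc2)c(OCc2ccccc2)c1Oc1cc(OCc2ccccc2)c(Oc2cc(OCc3ccccc3)c(OCc3ccccc3)c(OCc3ccccc3)c2Oc2cc(Oc3cc(OCc4ccccc4)c(OCc4ccccc4)c(OCc4ccccc4)c3)c(OCc3ccccc3)c(OCc3ccccc3)c2)c(OCc2ccccc2)c1 | intermediate (not isolated)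
36 | pentamer phenol: 3,4,5-tris(benzyloxy)-2-(aryloxy)phenol, aryloxy = oxy residue of 33 | Oc1cc(OCc2ccccc2)c(OCc2ccccc2)c(OCc2ccccc2)c1Oc1cc(OCc2ccccc2)c(Oc2cc(OCc3ccccc3)c(OCc3ccccc3)c(OCc3ccccc3)c2Oc2cc(Oc3cc(OCc4ccccc4)c(OCc4ccccc4)c(OCc4ccccc4)c3)c(OCc3ccccc3)c(OCc3ccccc3)c2)c(OCc2ccccc2)c1 | intermediate
37 | octadeca-O-benzyl ether of the target | c6ccccc6COc1cc(OCc6ccccc6)c(Oc2cc(OCc6ccccc6)c(OCc6ccccc6)c(Oc3cc(OCc6ccccc6)c(OCc6ccccc6)c(OCc6ccccc6)c3Oc3cc(OCc6ccccc6)c(Oc4cc(OCc6ccccc6)c(OCc6ccccc6)c(OCc6ccccc6)c4Oc4cc(OCc6ccccc6)c(OCc6ccccc6)c(Oc5cc(OCc6ccccc6)c(OCc6ccccc6)c(OCc6ccccc6)c5)c4)c(OCc6ccccc6)c3)c2)c(OCc6ccccc6)c1 | intermediate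
38 | target heptamer CNP0137585.0 | Oc1cc(O)c(Oc2cc(O)c(O)c(Oc3cc(O)c(O)c(O)c3Oc3cc(O)c(Oc4cc(O)c(O)c(O)c4Oc4cc(O)c(O)c(Oc5cc(O)c(O)c(O)c5)c4)c(O)c3)c2)c(O)c1 | target

## Step count and risks

Total steps: 25. Longest linear sequence: 14 (steps 1, 2, 3, 4, 16, 17, 18, 19, 20, 21, 22, 23, 24, 25).

Three steps most likely to fail:

**Step 13 (Claisen/Dieckmann construction of ring A).** Acylation of a stabilised enolate by a malonate ester needs forcing conditions, and self-condensation of 19 competes. The fallback sets out from pentamer phenol 36 (with blocks 10 and 16) and comes back at 37; steps 12–15 and 24 then fall away. Ring B and ring A are added by two more coupling/oxidation cycles. 36 is coupled with iodoaldehyde 10 (CuI, picolinic acid, K3PO4, DMSO) to give the hexamer aldehyde F1. Baeyer–Villiger oxidation with mCPBA gives the hexamer formate F2, and methanolysis gives the hexamer phenol F3. F3 is coupled with bromoaldehyde 16 under the same copper conditions to give the heptamer aldehyde F4. This is oxidised to the heptamer formate F5 and cleaved to the heptamer phenol F6. Benzylation of F6 (BnBr, K2CO3, DMF) gives 37.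

**Step 20 (tri-ortho-substituted D–E ether).** The bromide of 16 is flanked by two benzyloxy groups, so copper insertion may be slow and hydrodebromination may win. The fallback sets out from 16 and 30 and comes back at 31, replacing copper catalysis by a metal-free SNAr. 16 is protected with ethylene glycol (TsOH, toluene, Dean–Stark) as the bromo dioxolane F7. Bromine–lithium exchange (n-BuLi, THF, −78 °C) and quenching with NFSI give the fluoro dioxolane F8. Aqueous HCl in THF releases 3,5-bis(benzyloxy)-4-fluorobenzaldehyde F9. The phenoxide of 30 (K2CO3, DMSO, 120 °C) displaces the fluoride para to the formyl group to give 31.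

**Step 24 (late union of two large fragments).** A di-ortho Ullmann coupling at low concentration may stall. The fallback sets out from 24 and 36 and comes back at 37, changing from Cu(I) halide coupling to an oxidative boron-based coupling at room temperature. 24 undergoes iodine–magnesium exchange (i-PrMgCl·LiCl, THF, −20 °C), borylation with B(OMe)3 and mild aqueous work-up to give the arylboronic acid F10. F10 is joined to phenol 36 by Chan–Lam–Evans coupling (Cu(OAc)2, pyridine, 4 Å MS, CH2Cl2, air, rt) to give 37.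

## Further compounds

F1 | step 13 | hexamer aldehyde: 3,4-bis(benzyloxy)-5-(aryloxy)benzaldehyde, aryloxy = oxy residue of 36 | O=Cc2cc(OCc6ccccc6)c(OCc6ccccc6)c(Oc3cc(OCc6ccccc6)c(OCc6ccccc6)c(OCc6ccccc6)c3Oc3cc(OCc6ccccc6)c(Oc4cc(OCc6ccccc6)c(OCc6ccccc6)c(OCc6ccccc6)c4Oc4cc(OCc6ccccc6)c(OCc6ccccc6)c(Oc5cc(OCc6ccccc6)c(OCc6ccccc6)c(OCc6ccccc6)c5)c4)c(OCc6ccccc6)c3)c2
F2 | step 13 | hexamer formate: formate ester of F3 | O=COc2cc(OCc6ccccc6)c(OCc6ccccc6)c(Oc3cc(OCc6ccccc6)c(OCc6ccccc6)c(OCc6ccccc6)c3Oc3cc(OCc6ccccc6)c(Oc4cc(OCc6ccccc6)c(OCc6ccccc6)c(OCc6ccccc6)c4Oc4cc(OCc6ccccc6)c(OCc6ccccc6)c(Oc5cc(OCc6ccccc6)c(OCc6ccccc6)c(OCc6ccccc6)c5)c4)c(OCc6ccccc6)c3)c2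
F3 | step 13 | hexamer phenol: 3,4-bis(benzyloxy)-5-(aryloxy)phenol, aryloxy = oxy residue of 36 | Oc2cc(OCc6ccccc6)c(OCc6ccccc6)c(Oc3cc(OCc6ccccc6)c(OCc6ccccc6)c(OCc6ccccc6)c3Oc3cc(OCc6ccccc6)c(Oc4cc(OCc6ccccc6)c(OCc6ccccc6)c(OCc6ccccc6)c4Oc4cc(OCc6ccccc6)c(OCc6ccccc6)c(Oc5cc(OCc6ccccc6)c(OCc6ccccc6)c(OCc6ccccc6)c5)c4)c(OCc6ccccc6)c3)c2
F4 | step 13 | heptamer aldehyde: 3,5-bis(benzyloxy)-4-(aryloxy)benzaldehyde, aryloxy = oxy residue of F3 | O=Cc1cc(OCc6ccccc6)c(Oc2cc(OCc6ccccc6)c(OCc6ccccc6)c(Oc3cc(OCc6ccccc6)c(OCc6ccccc6)c(OCc6ccccc6)c3Oc3cc(OCc6ccccc6)c(Oc4cc(OCc6ccccc6)c(OCc6ccccc6)c(OCc6ccccc6)c4Oc4cc(OCc6ccccc6)c(OCc6ccccc6)c(Oc5cc(OCc6ccccc6)c(OCc6ccccc6)c(OCc6ccccc6)c5)c4)c(OCc6ccccc6)c3)c2)c(OCc6ccccc6)c1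
F5 | step 13 | heptamer formate: formate ester of F6 | O=COc1cc(OCc6ccccc6)c(Oc2cc(OCc6ccccc6)c(OCc6ccccc6)c(Oc3cc(OCc6ccccc6)c(OCc6ccccc6)c(OCc6ccccc6)c3Oc3cc(OCc6ccccc6)c(Oc4cc(OCc6ccccc6)c(OCc6ccccc6)c(OCc6ccccc6)c4Oc4cc(OCc6ccccc6)c(OCc6ccccc6)c(Oc5cc(OCc6ccccc6)c(OCc6ccccc6)c(OCc6ccccc6)c5)c4)c(OCc6ccccc6)c3)c2)c(OCc6ccccc6)c1
F6 | step 13 | heptamer phenol: 3,5-bis(benzyloxy)-4-(aryloxy)phenol, aryloxy = oxy residue of F3 | Oc1cc(OCc6ccccc6)c(Oc2cc(OCc6ccccc6)c(OCc6ccccc6)c(Oc3cc(OCc6ccccc6)c(OCc6ccccc6)c(OCc6ccccc6)c3Oc3cc(OCc6ccccc6)c(Oc4cc(OCc6ccccc6)c(OCc6ccccc6)c(OCc6ccccc6)c4Oc4cc(OCc6ccccc6)c(OCc6ccccc6)c(Oc5cc(OCc6ccccc6)c(OCc6ccccc6)c(OCc6ccccc6)c5)c4)c(OCc6ccccc6)c3)c2)c(OCc6ccccc6)c1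
F7 | step 20 | 2-[3,5-bis(benzyloxy)-4-bromophenyl]-1,3-dioxolane | Brc1c(OCc2ccccc2)cc(C2OCCO2)cc1OCc1ccccc1
F8 | step 20 | 2-[3,5-bis(benzyloxy)-4-fluorophenyl]-1,3-dioxolane | Fc1c(OCc2ccccc2)cc(C2OCCO2)cc1OCc1ccccc1
F9 | step 20 | 3,5-bis(benzyloxy)-4-fluorobenzaldehyde | O=Cc1cc(OCc2ccccc2)c(F)c(OCc2ccccc2)c1
F10 | step 24 | {2,3-bis(benzyloxy)-5-[2,4,6-tris(benzyloxy)phenoxy]phenyl}boronic acid | OB(O)c1cc(Oc2c(OCc3ccccc3)cc(OCc3ccccc3)cc2OCc2ccccc2)cc(OCc2ccccc2)c1OCc1ccccc1
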